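## Structural features

Didemnimide D (8) is a 3,4-di(heteroaryl)maleimide: a 1H-pyrrole-2,5-dione ring carries on its two alkene carbons, through single C(sp2)–C(sp2) bonds, C3 of a 6-bromo-1H-indole and C5 of a 1-methylimidazole, so that three ring systems sit in a row around a tetrasubstituted C3=C4 double bond. Compound 8 has no stereocentre; stereocentres appear only if this alkene is saturated, as two adjacent CH centres (C3 and C4 of a succinimide) that each bear one heteroaryl group. The fragile points are the aryl C6–Br bond (zerovalent palladium, halogen–metal exchange, hydrogenolysis), the imide (acidic N–H, ring opening by hydroxide or amines), the free indole N–H with its oxidisable C2=C3 bond, and the basic, nucleophilic, metal-binding imidazole N3. The real difficulty is to place two different heteroaryl groups on the two alkene carbons of a symmetrical core without statistical mixtures and without letting a metal meet the aryl bromide. The two aryl–alkene bonds are not alike: imidazole C5 is a poor carbon nucleophile and has to be delivered as an organometallic, whereas indole C3 is the most nucleophilic carbon of free 6-bromoindole. The key step uses this difference, and the fact that the maleimide alkene stands one oxidation level above a succinimide: the bond from C3 of the imide ring to indole C3 is made by attack of indole C3 on the C–H alkene carbon of a maleimide that already carries the imidazole.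

## Logic of the disconnections

From 8 to 7. No skeletal bond is cut; the C3=C4 double bond of the imide ring is taken back to two C–H centres. The saturated carbon next to indole C3 is the product carbon of a conjugate addition, so this change of oxidation level uncovers a Michael retron that 8 does not show. The gain is strategic, not in atom count, and it costs two stereocentres that have no meaning. The forward step must remove exactly these two hydrogens, starting with hydride abstraction at the C–H flanked by the indole, and leave indole C2, C6–Br and both N–H groups alone.

From 7 to 5 and 6. The bond between indole C3 and the neighbouring ring carbon of 7 is cut. The indole carbon is the natural nucleophile and the ring carbon is β to a carbonyl, so the polarity of the cut matches the innate reactivity of both pieces. The gain is large: 6 is split off intact as a purchased compound, and what remains, 5, carries only one substituent on its alkene. The forward step must attack through C3 and not N1 of 6, and at the C–H alkene carbon of 5 and not at the substituted one. It must also run without metal or base, so that C6–Br and the N–H groups stay unprotected.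

From 5 to 3 and 4. The bond between the alkene carbon of the imide ring and imidazole C5 is cut. Imidazole C5 cannot serve as a Friedel–Crafts nucleophile, so it is given a metal in 4, and the alkene carbon is given a halogen in 3 that the two carbonyls activate towards oxidative addition. Both pieces are then small, and the 1,5-substitution pattern of the imidazole is fixed by where the metal sits in 4. The forward coupling must tolerate the acidic imide N–H; it is placed before 6 enters, so palladium never sees an aryl bromide.

From 3 by way of 2 to 1. The C–Br bond is removed by functional group interconversion: 3 results from adding bromine across the alkene of 1 and eliminating once from 2. This leads to the simplest possible starting material. The forward sequence must stop after a single elimination, which the structure ensures, since 3 has no sp3 C–H left.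

## Other disconnections considered

Alternative 1: The cut takes the whole imide ring apart at C2–C3, C4–C5 and C5–N1. C3 and C4 then come from the triple bond of tert-butyl 6-bromo-3-[(1-methyl-1H-imidazol-5-yl)ethynyl]-1H-indole-1-carboxylate A1, N1 and one carbonyl carbon from 2,4-dimethoxybenzyl isocyanate A2, and the other carbonyl carbon from carbon monoxide A3. In the forward direction Ru3(CO)12 under a pressure of A3 would join A1, A2 and A3 to the doubly protected maleimide A4, presumably by oxidative cyclisation of alkyne and isocyanate at ruthenium, insertion of A3 and reductive elimination.
- In its favour: three bonds and the ring form in one operation, and the maleimide arrives at its final oxidation level. The orientation of the alkyne is irrelevant because both carbonyls are alike. On these two points, no dehydrogenation and no regiochemical question, the alternative is better than the chosen plan.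
- Against it here: A1 is not commercial, and its alkyne would have to come from a Sonogashira coupling at indole C3 that distinguishes a carbon–iodine bond from C6–Br. Imidazole N3 is a strong ligand for low-valent ruthenium, and an electron-rich diheteroaryl alkyne is an untested substrate type for this cyclisation. The carbamate of A1 would be exposed to temperatures well above 100 °C, and pressurised, toxic A3 is required. Two protecting groups must come off A4 afterwards, and the benzylic group that A2 brings in leaves an imide nitrogen only in hot strong acid.
- Comparison: structurally the alternative is more convergent. Mechanistically it rests on a three-component organometallic cascade, where the chosen plan rests on a proton-catalysed polar addition whose selectivity follows from the substrate. In step economy it should need about twice the four steps of the chosen plan once the making of A1 and the deprotections of A4 are counted.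

Alternative 2: The cut opens the pyrrole ring of the indole at C3–C3a and N1–C2. This leads to 5-bromo-2-iodoaniline A5 and 1-(2,4-dimethoxybenzyl)-3-(1-methyl-1H-imidazol-5-yl)-4-[(trimethylsilyl)ethynyl]-1H-pyrrole-2,5-dione A6. In the forward direction Pd(OAc)2, K2CO3 and LiCl in hot DMF would add the aryl group of A5 to the alkyne carbon of A6 that carries the maleimide and close N1–C2 by reductive elimination, giving the 2-silylindole A7 (Larock heteroannulation).
- In its favour: the position of bromine is fixed by the substitution of A5. The silyl group steers the aryl group to the correct alkyne carbon, so the indole C3–maleimide link is as secure as the CH-versus-substituted-carbon selectivity of the chosen plan; on regiocontrol the two are equal. The maleimide is at its final oxidation level throughout, so no stereoisomers and no oxidation step occur, which is a point in favour of the alternative.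
- Against it here: the indole that this step builds can be bought intact as 6, so a ring is constructed that need not be. A6 would itself have to be assembled by two successive cross-couplings on a protected imide core. A6 is also an ynone-like double Michael acceptor that would be exposed to a primary aniline, carbonate and chloride at about 100 °C. Zerovalent palladium would have to select the carbon–iodine bond and then leave the C–Br bonds of A5 and A7 untouched for the whole reaction. Afterwards the C2–Si bond and the benzylic group on nitrogen of A7 must be cleaved.
- Comparison: structurally it makes two bonds and a ring where the chosen plan makes one bond. Mechanistically it has more points of failure: chemoselective oxidative addition, insertion into an electron-poor alkyne, and competing conjugate additions. In step economy it is clearly longer, about seven steps against four.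

Alternative 3: The cut is the C3–C4 bond of the succinimide. This leads to the unsymmetrical diacylamine tert-butyl 6-bromo-3-{2-[(2,4-dimethoxybenzyl)[(1-methyl-1H-imidazol-5-yl)acetyl]amino]-2-oxoethyl}-1H-indole-1-carboxylate A8. In the forward direction two equivalents of LiN(SiMe3)2 would convert A8 into its bis-enolate, and CuCl2 as a one-electron oxidant (divalent copper) would couple the two α-carbons within the tether to the trans-succinimide A9.
- In its favour: the tether guarantees cross-coupling over homocoupling, and there is no regiochemical question at all, which is better than the chosen plan. No palladium is used anywhere; in this it is the equal of the chosen plan, where palladium is used only before 6 arrives. A9 stands at the same oxidation level as 7, so the same kind of dehydrogenation would finish the skeleton, and here the two plans are equal.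
- Against it here: A8 would need two successive N-acylations with two different heteroarylacetyl groups. The second is the acylation of a secondary amide nitrogen with an activated imidazolylacetyl group, which is prone to self-acylation and ketene formation. The strong base meets an indole carbamate that can transfer its acyl group. Copper is chelated by the imidazole. Oxidative enolate couplings are radical processes of modest reliability. After the dehydrogenation of A9 two protecting groups still have to be removed.
- Comparison: structurally it forms the central C–C bond and the ring together, but A9 needs two protecting groups that 7 does not. Mechanistically a low-temperature dianion oxidation is less predictable than an acid-mediated addition. In step economy it would be about twice as long as the chosen plan.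

Key step: step 3

Remark on the chemistry: the descriptors written for 7 correspond to the trans pair (3S,4S)/(3R,4R). It is assumed that bromination and dehydrobromination of 1 are run as one operation through the crude dibromide, that 5 is stored and reacted as its solution in acetic acid (N3 protonated, which suppresses intermolecular aza-Michael addition), and that 7 is carried forward as whatever diastereomer mixture forms.

## Route

Step 1
Reactants: 1 maleimide (1H-pyrrole-2,5-dione)
Product: 3 3-bromo-1H-pyrrole-2,5-dione (bromomaleimide), via trans-2,3-dibromosuccinimide 2 (not isolated)
Conditions: Br2 (1.05 equiv), CHCl3, reflux; concentrate; then Et3N (1.1 equiv), THF, 0 °C to rt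
Reagents that add atoms: bromine, BrBr
Why: Bromination–dehydrobromination of an enone-type alkene: anti addition of bromine should give the trans-dibromide 2 as a racemate (its two stereocentres are set by the anti addition and lost again at once), then Et3N removes the acidic C–H next to a carbonyl and bromide leaves from the neighbouring carbon (E1cB-type elimination). The sequence should stop at 3 because the alkenyl bromide has no sp3 C–H left.

Step 2
Reactants: 3 3-bromo-1H-pyrrole-2,5-dione; 4 1-methyl-5-(tributylstannyl)-1H-imidazole
Product: 5 3-(1-methyl-1H-imidazol-5-yl)-1H-pyrrole-2,5-dione
Conditions: Pd2(dba)3 (2.5 mol %), tri(2-furyl)phosphine (10 mol %), CuI (10 mol %), DMF, 60 °C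
Reagents that add atoms: none
Why: Migita–Kosugi–Stille coupling: zerovalent palladium inserts into the activated alkenyl C–Br bond of 3, the imidazol-5-yl group is transferred from tin (CuI assists the transmetalation) and reductive elimination forms the alkene–imidazole C5 bond, with the attachment next to N-methyl fixed by the position of tin. The medium is neutral, so the imide N–H is tolerated, no aryl bromide is present yet, and no stereocentre is formed.

Step 3
Reactants: 5 3-(1-methyl-1H-imidazol-5-yl)-1H-pyrrole-2,5-dione; 6 6-bromo-1H-indole
Product: 7 trans-3-(6-bromo-1H-indol-3-yl)-4-(1-methyl-1H-imidazol-5-yl)pyrrolidine-2,5-dione (racemate; 3S,4S enantiomer drawn)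
Conditions: 6 (1.5 equiv), AcOH, 110 °C, N2
Reagents that add atoms: none
Why: Friedel–Crafts-type Michael addition of an indole to a maleimide under Brønsted acid catalysis, the closest known reaction type being the addition of indoles through C3 to maleimides in hot acetic acid. Acetic acid protonates imidazole N3 of 5, which removes the only competing nucleophile and makes the unsubstituted alkene carbon the β-position of both an enone and a vinylimidazolium. C3 of 6, its most nucleophilic carbon, attacks this carbon (C4–H of 5); the enol that results at the imidazolyl-bearing carbon is conjugated with the imidazolium ring, whereas attack at the substituted carbon would build a quaternary centre and forgo this stabilisation. Loss of the proton from C3 of the indoleninium restores the indole and tautomerisation of the enol completes the succinimide, so one skeletal bond is formed and no ring is closed. The stereocentre at the indolyl-bearing carbon arises without control from achiral partners (racemate), and the one at the imidazolyl-bearing carbon is set by protonation of the enol and can equilibrate by enolisation in hot acid towards the trans isomer, in which the two heteroaryl groups are apart; neither matters because step 4 removes both. The step needs C3 over N1 selectivity at the indole, secured by the acidic medium in which the indole nitrogen is never deprotonated, and CH over C(imidazolyl) selectivity at the alkene, secured by sterics and by the enol stabilisation. With no metal and no base present, C6–Br and the indole and imide N–H groups need no protection.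

Step 4
Reactants: 7 trans-3-(6-bromo-1H-indol-3-yl)-4-(1-methyl-1H-imidazol-5-yl)pyrrolidine-2,5-dione
Product: 8 didemnimide D, 3-(6-bromo-1H-indol-3-yl)-4-(1-methyl-1H-imidazol-5-yl)-1H-pyrrole-2,5-dione
Conditions: DDQ (1.1 equiv), 1,4-dioxane, 25 to 60 °C
Reagents that add atoms: none
Why: Quinone dehydrogenation, the standard conversion of 3-indolylsuccinimides into 3-indolylmaleimides: DDQ abstracts hydride from the C–H that carries the indole (the cation is a 3-alkylideneindoleninium), and loss of the neighbouring acidic proton gives the maleimide alkene conjugated with both heteroaryl groups. Both stereocentres of 7 are erased, so its diastereomer ratio is irrelevant, and C6–Br, the N–H groups and the imidazole should not be oxidised under these neutral conditions.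

## Compound list

1 | maleimide (1H-pyrrole-2,5-dione) | O=C1C=CC(=O)N1 | starting material
2 | trans-2,3-dibromosuccinimide (racemate; 3S,4S enantiomer drawn; not isolated) | O=C1NC(=O)[C@H](Br)[C@H]1Br | intermediate
3 | 3-bromo-1H-pyrrole-2,5-dione (bromomaleimide) | O=C1NC(=O)C(Br)=C1 | intermediate
4 | 1-methyl-5-(tributylstannyl)-1H-imidazole | CCCC[Sn](CCCC)(CCCC)c1cncn1C | starting material
5 | 3-(1-methyl-1H-imidazol-5-yl)-1H-pyrrole-2,5-dione | Cn1cncc1C1=CC(=O)NC1=O | intermediate
6 | 6-bromo-1H-indole | Brc1ccc2cc[nH]c2c1 | starting material
7 | trans-3-(6-bromo-1H-indol-3-yl)-4-(1-methyl-1H-imidazol-5-yl)pyrrolidine-2,5-dione (racemate; 3S,4S enantiomer drawn) | O=C1NC(=O)[C@H](c2cncn2C)[C@H]1c1c[nH]c2cc(Br)ccc12 | intermediate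
8 | didemnimide D | Cn1cncc1C1=C(c2c[nH]c3cc(Br)ccc23)C(=O)NC1=O | target

## Step count and risks

Total step count: 4. Longest linear sequence: 4 steps, from 1 to 8; 4 and 6 are purchased and enter in steps 2 and 3.

Least certain steps:

Step 3 (key step). The addition may stall, because the heteroaryl-substituted alkene is more hindered than that of maleimide itself and the bromine lowers the nucleophilicity of the indole. Acid-induced self-condensation of the indole and leakage to attack through N1 or at the substituted alkene carbon could then compete. Fallback: the conjugate addition is given up for an addition–elimination at the maleimide oxidation level, with the imidazole introduced last. It sets out from 6 and comes back to the route at 8. Compound 6 is deprotonated with EtMgBr in THF/toluene to 6-bromoindol-1-ylmagnesium bromide F1. About 2.2 equivalents of F1 are used; the first is consumed by the imide N–H and returns as 6 on work-up. F1 attacks through C3 purchased 2,3-dibromomaleimide F2 and expels bromide, giving 3-bromo-4-(6-bromo-1H-indol-3-yl)-1H-pyrrole-2,5-dione F3. A Stille coupling of F3 with 4 under the conditions of step 2 should then give 8 directly, since the alkenyl bromide on the electron-poor ring should undergo oxidative addition to zerovalent palladium well before the aryl C6–Br does.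

Step 2. The coupling may stall through protodestannylation of the electron-rich imidazolylstannane by the acidic imide N–H and through binding of the imidate or of imidazole N3 to palladium. Conjugate addition of imidazole N3 to the bromomaleimide is a further drain. Fallback: the imide nitrogen is masked before the coupling. It sets out from 3 and comes back at 5. N-Alkylation of 3 with 4-methoxybenzyl chloride and K2CO3 in DMF should give 3-bromo-1-(4-methoxybenzyl)-1H-pyrrole-2,5-dione F4. Stille coupling of F4 with 4 (Pd2(dba)3, tri(2-furyl)phosphine, CuI, DMF) should give 1-(4-methoxybenzyl)-3-(1-methyl-1H-imidazol-5-yl)-1H-pyrrole-2,5-dione F5. Acidolysis of the benzylic group in refluxing CF3CO2H with anisole as cation trap, conditions under which the imidazolium-substituted maleimide is inert, should return 5.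

Step 4. Hydride abstraction may be overtaken by attack of the nucleophilic imidazole N3 or of the indole on the quinone, or by over-oxidation of the diaryl maleimide triene towards cyclised products. The acidic hydroquinone that forms may also precipitate the substrate as its imidazolium salt and stop the reaction. Fallback: the dehydrogenation is done by enolate halogenation and elimination instead of hydride abstraction. It sets out from 7 and comes back at 8. Treatment of 7 with LiN(SiMe3)2 (3.3 equiv, THF, −78 °C) removes both N–H protons and the more acidic α-C–H at the imidazolyl-bearing carbon. Iodine then gives 3-(6-bromo-1H-indol-3-yl)-4-iodo-4-(1-methyl-1H-imidazol-5-yl)pyrrolidine-2,5-dione F6, which is not isolated. On warming, the remaining base removes the neighbouring α-proton and iodide is lost to give 8.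

## Further compounds

F1 | step 3 | 6-bromoindol-1-ylmagnesium bromide | Br[Mg]n1ccc2ccc(Br)cc21
F2 | step 3 | 2,3-dibromomaleimide (3,4-dibromo-1H-pyrrole-2,5-dione; purchased) | O=C1NC(=O)C(Br)=C1Br
F3 | step 3 | 3-bromo-4-(6-bromo-1H-indol-3-yl)-1H-pyrrole-2,5-dione | O=C1NC(=O)C(c2c[nH]c3cc(Br)ccc23)=C1Br
F4 | step 2 | 3-bromo-1-(4-methoxybenzyl)-1H-pyrrole-2,5-dione | COc1ccc(CN2C(=O)C=C(Br)C2=O)cc1
F5 | step 2 | 1-(4-methoxybenzyl)-3-(1-methyl-1H-imidazol-5-yl)-1H-pyrrole-2,5-dione | COc1ccc(CN2C(=O)C=C(c3cncn3C)C2=O)cc1
F6 | step 4 | 3-(6-bromo-1H-indol-3-yl)-4-iodo-4-(1-methyl-1H-imidazol-5-yl)pyrrolidine-2,5-dione (diastereomer mixture, configuration undefined) | Cn1cncc1C1(I)C(c2c[nH]c3cc(Br)ccc23)C(=O)NC1=O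
A1 | alternative 1 | tert-butyl 6-bromo-3-[(1-methyl-1H-imidazol-5-yl)ethynyl]-1H-indole-1-carboxylate | Cn1cncc1C#Cc1cn(C(=O)OC(C)(C)C)c2cc(Br)ccc12
A2 | alternative 1 | 2,4-dimethoxybenzyl isocyanate | COc1ccc(CN=C=O)c(OC)c1
A3 | alternative 1 | carbon monoxide | [C-]#[O+]
A4 | alternative 1 | tert-butyl 6-bromo-3-[1-(2,4-dimethoxybenzyl)-4-(1-methyl-1H-imidazol-5-yl)-2,5-dioxo-2,5-dihydro-1H-pyrrol-3-yl]-1H-indole-1-carboxylate | COc1ccc(CN2C(=O)C(c3cncn3C)=C(c3cn(C(=O)OC(C)(C)C)c4cc(Br)ccc34)C2=O)c(OC)c1
A5 | alternative 2 | 5-bromo-2-iodoaniline | Nc1cc(Br)ccc1I
A6 | alternative 2 | 1-(2,4-dimethoxybenzyl)-3-(1-methyl-1H-imidazol-5-yl)-4-[(trimethylsilyl)ethynyl]-1H-pyrrole-2,5-dione | COc1ccc(CN2C(=O)C(c3cncn3C)=C(C#C[Si](C)(C)C)C2=O)c(OC)c1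
A7 | alternative 2 | 3-[6-bromo-2-(trimethylsilyl)-1H-indol-3-yl]-1-(2,4-dimethoxybenzyl)-4-(1-methyl-1H-imidazol-5-yl)-1H-pyrrole-2,5-dione | COc1ccc(CN2C(=O)C(c3cncn3C)=C(c3c([Si](C)(C)C)[nH]c4cc(Br)ccc34)C2=O)c(OC)c1
A8 | alternative 3 | tert-butyl 6-bromo-3-{2-[(2,4-dimethoxybenzyl)[(1-methyl-1H-imidazol-5-yl)acetyl]amino]-2-oxoethyl}-1H-indole-1-carboxylate | COc1ccc(CN(C(=O)Cc2cncn2C)C(=O)Cc2cn(C(=O)OC(C)(C)C)c3cc(Br)ccc23)c(OC)c1
A9 | alternative 3 | tert-butyl 6-bromo-3-[trans-1-(2,4-dimethoxybenzyl)-4-(1-methyl-1H-imidazol-5-yl)-2,5-dioxopyrrolidin-3-yl]-1H-indole-1-carboxylate (racemate; one enantiomer drawn) | COc1ccc(CN2C(=O)[C@H](c3cncn3C)[C@@H](c3cn(C(=O)OC(C)(C)C)c4cc(Br)ccc34)C2=O)c(OC)c1
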